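After 40 min I must say what stands in the flask, and the earlier runs are what I have.

| setting | epsilon | beta | theta | flask |
|---|---|---|---|---|
| J | 0.056 M | 0.056 M | 0.028 M | 0.056 M |
| X | 0.056 M | 0.056 M | 0.028 M | 0.056 M |
| E | 0.112 M | 0.112 M | 0.112 M | 0.112 M |
| Q | 0.73 mM | 0.73 mM | 0.73 mM | 0.73 mM |
| Z | 1.4 mM | 5.6 mM | 2.8 mM | 2.8 mM |
| remark | run made earlier | run made earlier | run made earlier |  |
| time |  |  |  | 40 min |

- epsilon (time / min: G / %, X / %): 6.00: 27.9, 48.4; 15.0: 43.3, 43.6; 30.0: 54.3, 36.5; 50.0: 63.2, 28.4
- beta (time / min: G / %, X / %): 4.00: 22.3, 47.5; 8.00: 34.5, 42.8; 20.0: 54.1, 29.4; 50.0: 73.7, 14.2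
- theta (time / min: G / %, X / %): 4.00: 23.1, 48.3; 8.00: 35.8, 46.1; 20.0: 55.4, 34.7; 50.0: 76.5, 18.1

(scatter of a reading: 0.5 percentage points)

- at 40 min, what has stopped the reaction, if anything has (it is still moving / E has run out first / all of J has reacted / no working catalyst is left / forward and back rates have come level)
- amount of G at 40 min, in percent of the J and X together charged
- amount of X at 40 min, in percent of the J and X together charged

- Q is single-handed; J and X are mirror images of each other, charged as a racemate, each of them at the stated concentration
- steps under discussion: E + Q + J -> Q + G; E + Q + X -> Q + D; J + Z <-> X + Z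
- the reaction counts as stopped when no species that holds the J and X together changes by six tenths of a point or more over the second half of the time

The bench rule for a racemate under single-handed Q is plain kinetic resolution: J burns away, X stays, and G stops at J's share of the charge, half. Applied honestly, it fails: epsilon holds 54.3% of G at 30.0 min, more than that share, so Z must be refilling J from X.

The border is a ratio. Taking J as the charge less G and X, the logarithm of its fall to the first theta reading gives a burn constant of 0.140 /min at full E. The fall of X in beta, over the mean gap between X and J and scaled to this flask's Z, gives a refill constant of 0.0338 /min. Their ratio is 0.242. This is the refill number, Z's refill constant over J's burn constant, and I divide it by the fraction of E left. Well below one the bench rule serves; nearer one, J over X settles towards number/(1+number).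

This flask's Z is twice epsilon's and half beta's, so it lies midway in the logarithm of Z. Interpolating both runs in log time and averaging, I commit to G 64.1% and X 24.9%, still moving. Counting D as nil, E left is 35.9%, so the number is 0.675.

The forecast says it is still moving, G 64.5% and X 23.5%, by “Stepping the charge forward by hand”; its X is 1.4 percentage points below mine.

The flask gives it is still moving, G 64.8% and X 24.6%.

    E + Q + J → Q + G (k = 33.9 /M²/s)
    E + Q + X → Q + D (k = 0.331 /M²/s)
    J + Z ⇌ X + Z, rate k3*[Z]*[J] forward; the back reaction follows from the equilibrium constant (k = 0.171 /M/s)

With 33.9% of E left at 40.0 min, my number, still the one read from the runs and carrying their scatter, comes to 0.715, which estimates J over X near 0.417; the flask holds 0.377. The neighbouring flask is charged with 0.028 M of E, a quarter of this flask's, and keeps 7.76% of its own charge at 40.0 min. My number read from the runs then comes to 12.5, which estimates J over X near 0.926; the neighbouring flask holds 0.871. At that time the neighbouring flask has J 35.8%, X 41.1% and G 22.8%.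

(The runs are simulated with constants of no real substance; the scatter is artificial.)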